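The seven-membered ring is traced back to a six-membered one (hydroazulene numbering). Without the formyl-bearing carbon C6, atoms C3a, C4, C5, C7, C8 and C8a form the cyclohexanone of a trans-hydrindane. Its C7 carbonyl and equatorial C4 oxygen are 1,3-related, an aldol pattern that six-ring rules can set. Adding dibromocarbene to the C5=C7 silyl enol ether and opening the resulting siloxy dibromocyclopropane inserts C6, enlarges the ring and leaves bromine on C6 as the handle for the aldehyde, all in one operation. The precursor is the tris(triethylsilyl) compound 13: C3 and C4 alcohols as ethers, the C7 ketone as its enol ether towards C5, all four stereocentres in place.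

Key step: step 9

Remark (labels): the atom labels of the target are used for every compound (C3 carbinol, C3a ring-fusion CH, C4 CH–O, C5, C6, C7, C8, C8a quaternary C–CH3). β is the face of the C8a methyl and α the opposite face.
Remark (assumption): the antipode of the chiral NHC ligand in step 2 is chosen so that methyl is delivered to the enone face giving (R)-6; both antipodes are accessible.
Remark (design): the enol ether is a triethylsilyl ether made by soft enolisation. It should resist tert-butoxide better than a trimethylsilyl ether, and its formation avoids a free enolate with a leaving group on C4. The C7 configuration drawn for 17–20 is the expected one and is erased in step 11.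

Step 1
Reactants: 1 3-ethoxycyclopent-2-en-1-one; 2 2-methylallylmagnesium chloride
Product: 4 3-(2-methylallyl)cyclopent-2-en-1-one, via chloromagnesium alkoxide 3 (not isolated)
Conditions: 2 (1.2 equiv), THF, 0 °C; then 1 M HCl, 0 °C, brief contact
Reagents that add atoms: none
Why: 1,2-Addition of the Grignard reagent to the vinylogous ester, then acid-induced loss of ethanol with carbonyl transposition (Stork–Danheiser-type sequence), gives the β-substituted enone, and short cold acid contact should keep the 1,1-disubstituted alkene out of conjugation.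

Step 2
Reactants: 4 3-(2-methylallyl)cyclopent-2-en-1-one
Product: 6 (R)-triethyl{[3-methyl-3-(2-methylallyl)cyclopent-1-en-1-yl]oxy}silane, via dimethylaluminium enolate 5 (not isolated)
Conditions: Me3Al (2 equiv), Cu(OTf)2 (5 mol %), chiral sulfonate-bearing bidentate NHC·Ag(I) complex (2.5 mol %), THF, −78 °C; then TESOTf, −78 → 0 °C
Reagents that add atoms: trimethylaluminium C[Al](C)C; triethylsilyl trifluoromethanesulfonate CC[Si](CC)(CC)OS(=O)(=O)C(F)(F)F
Why: Copper-catalysed asymmetric conjugate addition of an alkylaluminium to a β-substituted cyclopentenone sets the quaternary centre C8a under catalyst control, and O-silylation of the aluminium enolate locks the enolate regiochemistry at C3=C3a.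

Step 3
Reactants: 6 (R)-triethyl{[3-methyl-3-(2-methylallyl)cyclopent-1-en-1-yl]oxy}silane
Product: 7 (2S,3R)-2-(hydroxymethyl)-3-methyl-3-(2-methylallyl)cyclopentan-1-one (CH2OH cis to CH3)
Conditions: 37% aq. HCHO, Yb(OTf)3 (10 mol %), THF, rt
Reagents that add atoms: formaldehyde C=O
Why: The lanthanide-triflate-catalysed Mukaiyama aldol reaction with aqueous formaldehyde forms C3a–C4 on the enol ether face anti to the larger methallyl group, placing CH2OH cis to the methyl group, which is also the arrangement favoured if this epimerisable centre equilibrates.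

Step 4
Reactants: 7 (2S,3R)-2-(hydroxymethyl)-3-methyl-3-(2-methylallyl)cyclopentan-1-one
Product: 8 (1R,2S,3R)-2-(hydroxymethyl)-1-isopropyl-3-methyl-3-(2-methylallyl)cyclopentan-1-ol (OH, CH2OH and CH3 all cis)
Conditions: i-PrMgCl/CeCl3 (4 equiv each, premixed in THF, −78 °C), −78 → −20 °C; aq. NH4Cl
Reagents that add atoms: isopropylmagnesium chloride CC(C)[Mg]Cl
Why: The weakly basic organocerium reagent (first equivalent consumed by the OH) adds to the hindered, enolisable ketone from the α face, anti to the neighbouring CH2O–metal substituent, so the C3 hydroxyl should end up cis to C4.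

Step 5
Reactants: 8 (1R,2S,3R)-2-(hydroxymethyl)-1-isopropyl-3-methyl-3-(2-methylallyl)cyclopentan-1-ol
Product: 9 1-[(1R,2S,3R)-3-hydroxy-2-(hydroxymethyl)-3-isopropyl-1-methylcyclopentyl]propan-2-one
Conditions: O3, CH2Cl2/MeOH, −78 °C; then Me2S, → rt
Reagents that add atoms: ozone [O-][O+]=O
Why: Ozonolysis with reductive work-up cleaves the only alkene to the methyl ketone (C7, with C5 as its methyl carbon) and touches no stereocentre.

Step 6
Reactants: 9 1-[(1R,2S,3R)-3-hydroxy-2-(hydroxymethyl)-3-isopropyl-1-methylcyclopentyl]propan-2-one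
Product: 10 (1R,2R,5R)-2-hydroxy-2-isopropyl-5-methyl-5-(2-oxopropyl)cyclopentane-1-carbaldehyde
Conditions: Dess–Martin periodinane (1.2 equiv), CH2Cl2, 0 °C → rt
Reagents that add atoms: none
Why: Dess–Martin oxidation takes the hindered primary alcohol to the aldehyde without base, the tertiary alcohol cannot be oxidised, and C3a is not put at risk (its descriptor changes only through CIP priorities).

Step 7
Reactants: 10 (1R,2R,5R)-2-hydroxy-2-isopropyl-5-methyl-5-(2-oxopropyl)cyclopentane-1-carbaldehyde
Product: 11 (3R,3aS,4S,8aR)-3,4-dihydroxy-3-isopropyl-8a-methyl-trans-hydrindan-7-one (3β-OH, 3aα-H, equatorial 4α-OH, 8aβ-CH3)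
Conditions: K2CO3 (0.3 equiv), MeOH, 0 °C, monitored; pH 7 buffer
Reagents that add atoms: none
Why: Reversible base-catalysed intramolecular aldol addition (6-enolendo-exo-trig; attack from C8 would need a four-membered ring) joins the methyl carbon C5 to C4, and equilibration should favour the trans-fused chair with the equatorial 4α-hydroxyl, whose axial epimer clashes with the C8a methyl, while the catalytic weak base keeps retro-aldol at C3–C3a, enolisation at the shielded C3a–H and E1cB loss of the poorly aligned equatorial hydroxyl slow.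

Step 8
Reactants: 11 (3R,3aS,4S,8aR)-3,4-dihydroxy-3-isopropyl-8a-methyl-trans-hydrindan-7-one
Product: 13 trans-hydrindane tris(triethylsilyl) compound (3β-OTES, 4α-OTES, C7-OTES enol ether with C5=C7), via bis(triethylsilyl) ketone 12 (not isolated)
Conditions: TESOTf (2.6 equiv), 2,6-lutidine, CH2Cl2, 0 °C → rt; then Et3N, TESOTf (1.5 equiv), 0 °C → rt; cold aq. NaHCO3; Et3N-deactivated SiO2
Reagents that add atoms: triethylsilyl trifluoromethanesulfonate CC[Si](CC)(CC)OS(=O)(=O)C(F)(F)F
Why: Silyl triflate with 2,6-lutidine caps the secondary and the hindered tertiary alcohol, and added triethylamine then brings about soft enolisation (O-silylation, then deprotonation of the oxocarbenium ion) without a free enolate that could expel the C4 oxygen, the double bond settling towards C5 because a C7=C8 bond next to the quaternary ring-fusion carbon strains a trans-fused bicycle.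

Step 9
Reactants: 13 trans-hydrindane tris(triethylsilyl) compound; 14 bromoform
Product: 16 6-bromo-3β,4α-bis(triethylsilyloxy)-3α-isopropyl-8aβ-methyl-trans-hydroazul-5-en-7-one, via siloxy dibromocyclopropane 15 (not isolated)
Conditions: 14 (3 equiv), KOt-Bu (3.5 equiv), pentane, −25 → 0 °C; filter (Celite), concentrate cold; then PhMe, 2,6-lutidine (0.2 equiv), 60–80 °C
Reagents that add atoms: none
Why: Potassium tert-butoxide converts bromoform by α-elimination into dibromocarbene, which adds as an electrophile in a concerted [2+1] cycloaddition to the electron-rich C5=C7 enol ether, most likely from the α face opposite the axial C8a methyl, forming C5–C6 and C6–C7 in cyclopropane 15. On warming, 15 opens by a disrotatory two-electron electrocyclic process in which the endo bromide departs, the shared C5–C7 bond breaks under the push of the silyloxy oxygen, and bromide takes the silyl group off the oxocarbenium ion to give the ring-cis 2-bromoenone. The closest known reaction type is the dihalocarbene ring expansion of cyclic silyl enol ethers to 2-halocycloalk-2-enones. The seven-membered ring is closed not by cyclisation of a chain but by ring enlargement: a three-membered ring is fused on by cheletropic addition and its inner bond is then cleaved, so the six-membered ring grows by one atom. No stereocentre is created, since C5 and C7 return to sp2, and C3, C3a, C4 and C8a are spectators. The step needs the carbon to enter between C5 and C7 and not between C7 and C8, which the enol ether position fixed in step 8 secures, and it needs the base-sensitive γ-silyloxy bromoenone to be kept from alkoxide, which the robust triethylsilyl enol ether allows because 15 should survive until the salts have been filtered off.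

Step 10
Reactants: 16 6-bromo-3β,4α-bis(triethylsilyloxy)-3α-isopropyl-8aβ-methyl-trans-hydroazul-5-en-7-one
Product: 17 the corresponding 6-bromo-5-en-7β-ol (7R expected)
Conditions: NaBH4, CeCl3·7H2O, MeOH/THF, −40 °C
Reagents that add atoms: none
Why: Luche reduction delivers hydride 1,2 to the 2-bromoenone, expected from the α face opposite the C8a methyl, and since C7 loses its stereocentre in step 11 either epimer serves.

Step 11
Reactants: 17 6-bromo-5-en-7β-ol
Product: 21 6-bromo-3β,4α-bis(triethylsilyloxy)-3α-isopropyl-8aβ-methyl-1,2,3,3a,4,5,8,8a-octahydroazulene (C6=C7), via sulfonylhydrazone adduct 18 (not isolated), via allylic sulfonylhydrazine 19 (not isolated), via allylic diazene 20 (not isolated)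
Conditions: IPNBSH (N-isopropylidene-N′-2-nitrobenzenesulfonylhydrazine), PPh3, DEAD, THF, 0 °C → rt; then CF3CH2OH/H2O (1:1), rt
Reagents that add atoms: none
Why: Mitsunobu displacement from the open α face, hydrolysis of the hydrazone and loss of sulfinic acid give a monoalkyl diazene whose retro-ene loss of dinitrogen (reductive allylic transposition) places hydrogen on C5 and moves the alkene regiospecifically to C6=C7, leaving the vinylic bromide on C6.

Step 12
Reactants: 21 6-bromo-octahydroazulene bis(triethylsilyl) ether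
Product: 24 3β,4α-bis(triethylsilyloxy)-3α-isopropyl-8aβ-methyl-1,2,3,3a,4,5,8,8a-octahydroazulene-6-carbaldehyde, via vinyllithium 22 (not isolated), via lithium hemiaminalate 23 (not isolated)
Conditions: t-BuLi (2.1 equiv), Et2O, −78 °C; DMF, −78 → 0 °C; H2O
Reagents that add atoms: N,N-dimethylformamide CN(C)C=O
Why: Bromine–lithium exchange keeps the alkene where it is, and formylation of the vinyllithium with DMF turns C6–Br into the conjugated aldehyde, the silyl ethers being inert at −78 °C.

Step 13
Reactants: 24 bis(triethylsilyl) enal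
Product: 25 (3R,3aS,4S,8aR)-3,4-dihydroxy-3-isopropyl-8a-methyl-1,2,3,3a,4,5,8,8a-octahydroazulene-6-carbaldehyde
Conditions: HF·pyridine, pyridine, THF, 0 °C → rt
Reagents that add atoms: none
Why: Fluoride-driven desilylation under buffered, mildly acidic conditions frees both alcohols without dehydrating the tertiary carbinol or disturbing the enal.

Step 14
Reactants: 26 4-hydroxybenzoic acid
Product: 28 4-(tert-butyldimethylsilyloxy)benzoic acid, via bis-silylated acid 27 (not isolated)
Conditions: TBSCl (2.4 equiv), imidazole, DMF, rt; then AcOH/THF/H2O (3:1:1), rt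
Reagents that add atoms: tert-butyldimethylsilyl chloride CC(C)(C)[Si](C)(C)Cl
Why: Exhaustive silylation followed by selective hydrolysis of the far more labile silyl ester leaves the acid-tolerant aryl silyl ether and gives the phenol-protected acid.

Step 15
Reactants: 25 diol enal; 28 4-(tert-butyldimethylsilyloxy)benzoic acid
Product: 30 (3R,3aS,4S,8aR)-6-formyl-3-hydroxy-3-isopropyl-8a-methyl-1,2,3,3a,4,5,8,8a-octahydroazulen-4-yl 4-(tert-butyldimethylsilyloxy)benzoate, via O-acylisourea 29 (not isolated)
Conditions: DCC, DMAP, CH2Cl2, rt → 40 °C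
Reagents that add atoms: none
Why: Steglich esterification acylates only the secondary C4 alcohol because the crowded tertiary C3 alcohol does not react with the acylpyridinium species, and C4 keeps its configuration since its C–O bond is not broken.

Step 16
Reactants: 30 silyl-protected ester
Product: 31 target, (3R,3aS,4S,8aR)-6-formyl-3-hydroxy-3-isopropyl-8a-methyl-1,2,3,3a,4,5,8,8a-octahydroazulen-4-yl 4-hydroxybenzoate
Conditions: TBAF, AcOH (1:1), THF, 0 °C
Reagents that add atoms: none
Why: Buffered fluoride cleaves the aryl silyl ether rapidly and leaves the benzoate ester, the enal and the tertiary alcohol untouched.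

Compound list
1 | 3-ethoxycyclopent-2-en-1-one | CCOC1=CC(=O)CC1 | starting material
2 | 2-methylallylmagnesium chloride | CC(=C)C[Mg]Cl | starting material
3 | chloromagnesium alkoxide of 3-ethoxy-1-(2-methylallyl)cyclopent-2-en-1-ol (racemic) | CCOC1=CC(CC(C)=C)(O[Mg]Cl)CC1 | intermediate
4 | 3-(2-methylallyl)cyclopent-2-en-1-one | CC(=C)CC1=CC(=O)CC1 | intermediate
5 | dimethylaluminium (R)-3-methyl-3-(2-methylallyl)cyclopent-1-en-1-olate | C[C@]1(CC(C)=C)CCC(O[Al](C)C)=C1 | intermediate
6 | (R)-triethyl{[3-methyl-3-(2-methylallyl)cyclopent-1-en-1-yl]oxy}silane | C[C@]1(CC(C)=C)CCC(O[Si](CC)(CC)CC)=C1 | intermediate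
7 | (2S,3R)-2-(hydroxymethyl)-3-methyl-3-(2-methylallyl)cyclopentan-1-one | O=C1CC[C@](C)(CC(C)=C)[C@H]1CO | intermediate
8 | (1R,2S,3R)-2-(hydroxymethyl)-1-isopropyl-3-methyl-3-(2-methylallyl)cyclopentan-1-ol | CC(C)[C@]1(O)CC[C@](C)(CC(C)=C)[C@H]1CO | intermediate
9 | 1-[(1R,2S,3R)-3-hydroxy-2-(hydroxymethyl)-3-isopropyl-1-methylcyclopentyl]propan-2-one | CC(C)[C@]1(O)CC[C@](C)(CC(C)=O)[C@H]1CO | intermediate
10 | (1R,2R,5R)-2-hydroxy-2-isopropyl-5-methyl-5-(2-oxopropyl)cyclopentane-1-carbaldehyde | CC(C)[C@]1(O)CC[C@](C)(CC(C)=O)[C@H]1C=O | intermediate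
11 | (3R,3aS,4S,8aR)-3,4-dihydroxy-3-isopropyl-8a-methyl-trans-hydrindan-7-one; systematic (1R,3aR,7S,7aS)-1,7-dihydroxy-3a-methyl-1-(propan-2-yl)octahydro-5H-inden-5-one | CC(C)[C@]1(O)CC[C@]2(C)CC(=O)C[C@H](O)[C@H]21 | intermediate
12 | 3β,4α-bis(triethylsilyloxy)-3α-isopropyl-8aβ-methyl-trans-hydrindan-7-one | CC(C)[C@]1(O[Si](CC)(CC)CC)CC[C@]2(C)CC(=O)C[C@H](O[Si](CC)(CC)CC)[C@H]21 | intermediate
13 | (3R,3aS,4S,8aR)-3,4,7-tris(triethylsilyloxy)-3-isopropyl-8a-methyl-trans-hydrind-5(7)-ene (silyl enol ether C5=C7) | CC(C)[C@]1(O[Si](CC)(CC)CC)CC[C@]2(C)CC(O[Si](CC)(CC)CC)=C[C@H](O[Si](CC)(CC)CC)[C@H]21 | intermediate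
14 | bromoform | BrC(Br)Br | starting material
15 | siloxy dibromocyclopropane, CBr2 (C6) bridging C5 and C7 on the α face of 13 | CC(C)[C@]1(O[Si](CC)(CC)CC)CC[C@]2(C)C[C@]3(O[Si](CC)(CC)CC)C(Br)(Br)[C@@H]3[C@H](O[Si](CC)(CC)CC)[C@H]21 | intermediate
16 | (3R,3aS,4R,8aR)-6-bromo-3-isopropyl-8a-methyl-3,4-bis(triethylsilyloxy)-2,3,3a,4,8,8a-hexahydroazulen-7(1H)-one (same spatial arrangement as 13; 4R by CIP priority of the bromoalkene) | CC(C)[C@]1(O[Si](CC)(CC)CC)CC[C@]2(C)CC(=O)C(Br)=C[C@H](O[Si](CC)(CC)CC)[C@H]21 | intermediate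
17 | (3R,3aS,4R,7R,8aR)-6-bromo-3-isopropyl-8a-methyl-3,4-bis(triethylsilyloxy)-1,2,3,3a,4,7,8,8a-octahydroazulen-7-ol (7β-OH) | CC(C)[C@]1(O[Si](CC)(CC)CC)CC[C@]2(C)C[C@@H](O)C(Br)=C[C@H](O[Si](CC)(CC)CC)[C@H]21 | intermediate
18 | 7α-[N-(2-nitrobenzenesulfonyl)-N′-isopropylidenehydrazinyl] derivative of 17 | CC(C)[C@]1(O[Si](CC)(CC)CC)CC[C@]2(C)C[C@H](N(N=C(C)C)S(=O)(=O)c3ccccc3[N+](=O)[O-])C(Br)=C[C@H](O[Si](CC)(CC)CC)[C@H]21 | intermediate
19 | 7α-[N-(2-nitrobenzenesulfonyl)hydrazinyl] compound | CC(C)[C@]1(O[Si](CC)(CC)CC)CC[C@]2(C)C[C@H](N(N)S(=O)(=O)c3ccccc3[N+](=O)[O-])C(Br)=C[C@H](O[Si](CC)(CC)CC)[C@H]21 | intermediate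
20 | 7α-diazenyl compound (allylic monoalkyl diazene) | CC(C)[C@]1(O[Si](CC)(CC)CC)CC[C@]2(C)C[C@H](N=N)C(Br)=C[C@H](O[Si](CC)(CC)CC)[C@H]21 | intermediate
21 | (3R,3aS,4S,8aR)-6-bromo-3-isopropyl-8a-methyl-3,4-bis(triethylsilyloxy)-1,2,3,3a,4,5,8,8a-octahydroazulene | CC(C)[C@]1(O[Si](CC)(CC)CC)CC[C@]2(C)CC=C(Br)C[C@H](O[Si](CC)(CC)CC)[C@H]21 | intermediate
22 | C6 vinyllithium derived from 21 | CC(C)[C@]1(O[Si](CC)(CC)CC)CC[C@]2(C)CC=C([Li])C[C@H](O[Si](CC)(CC)CC)[C@H]21 | intermediate
23 | lithium hemiaminalate (DMF adduct of 22; new carbinol carbon undefined) | CC(C)[C@]1(O[Si](CC)(CC)CC)CC[C@]2(C)CC=C(C(O[Li])N(C)C)C[C@H](O[Si](CC)(CC)CC)[C@H]21 | intermediate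
24 | (3R,3aS,4S,8aR)-3-isopropyl-8a-methyl-3,4-bis(triethylsilyloxy)-1,2,3,3a,4,5,8,8a-octahydroazulene-6-carbaldehyde | CC(C)[C@]1(O[Si](CC)(CC)CC)CC[C@]2(C)CC=C(C=O)C[C@H](O[Si](CC)(CC)CC)[C@H]21 | intermediate
25 | (3R,3aS,4S,8aR)-3,4-dihydroxy-3-isopropyl-8a-methyl-1,2,3,3a,4,5,8,8a-octahydroazulene-6-carbaldehyde | CC(C)[C@]1(O)CC[C@]2(C)CC=C(C=O)C[C@H](O)[C@H]21 | intermediate
26 | 4-hydroxybenzoic acid | OC(=O)c1ccc(O)cc1 | starting material
27 | tert-butyldimethylsilyl 4-(tert-butyldimethylsilyloxy)benzoate | CC(C)(C)[Si](C)(C)OC(=O)c1ccc(O[Si](C)(C)C(C)(C)C)cc1 | intermediate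
28 | 4-(tert-butyldimethylsilyloxy)benzoic acid | OC(=O)c1ccc(O[Si](C)(C)C(C)(C)C)cc1 | intermediate
29 | O-acylisourea from 28 and DCC | O=C(OC(=NC1CCCCC1)NC1CCCCC1)c1ccc(O[Si](C)(C)C(C)(C)C)cc1 | intermediate
30 | (3R,3aS,4S,8aR)-6-formyl-3-hydroxy-3-isopropyl-8a-methyl-1,2,3,3a,4,5,8,8a-octahydroazulen-4-yl 4-(tert-butyldimethylsilyloxy)benzoate | CC(C)[C@]1(O)CC[C@]2(C)CC=C(C=O)C[C@H](OC(=O)c3ccc(O[Si](C)(C)C(C)(C)C)cc3)[C@H]21 | intermediate
31 | (3R,3aS,4S,8aR)-6-formyl-3-hydroxy-3-isopropyl-8a-methyl-1,2,3,3a,4,5,8,8a-octahydroazulen-4-yl 4-hydroxybenzoate | CC(C)[C@]1(O)CC[C@]2(C)CC=C(C=O)C[C@H](OC(=O)c3ccc(O)cc3)[C@H]21 | target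

Total step count: 16. Longest linear sequence: 15 (steps 1–13, 15, 16); step 14 is a one-step branch.

Steps most likely to fail

1. Step 9 (key step).
- **Risk:** carbene capture may be slow at an alkene flanked by the bulky C4 silyl ether, so that desilylation of the enol ether by tert-butoxide and β-elimination at C4 compete. Alternatively the cyclopropane may open while base is still present, and the product then decays.
- **Fallback (same insertion of C6, different carbon source and trigger), from 13:** zinc-carbenoid cyclopropanation (Et2Zn, CH2I2, CH2Cl2, 0 °C) should give the siloxycyclopropane F1. FeCl3 in DMF/pyridine at 0 °C cleaves the shared C5–C7 bond oxidatively to the ring-enlarged 5-chloro ketone F2 (C5 epimers). NaOAc in warm MeOH removes hydrogen chloride to give the cycloheptenone F3. Addition of bromine (CH2Cl2, 0 °C) gives the 5,6-dibromo ketone F4, and treatment with Et3N rejoins the route at 16.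

2. Step 7.
- **Risk:** the ketol may lose water under the equilibrating conditions, or selectivity at C4 may erode before the closure is complete.
- **Fallback, from 10:** all material is pushed on purpose through aldol condensation (same base, warmer and longer, or MsCl/Et3N on the crude ketol mixture) to the trans-hydrindenone F5. Copper(I)-catalysed conjugate borylation (B2pin2, CuCl, NaOt-Bu, DPEphos, MeOH, THF) should then place boron on C4 from the α face, because the β face of C4 is screened by the C8a methyl and the C3 oxygen; this gives the 4α-boryl ketone F6. Oxidation with NaBO3·4H2O, which retains configuration, rejoins the route at 11.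

3. Step 11.
- **Risk:** the SN2 displacement at the C7 carbinol, which lies next to the neopentyl-type C8, may fail, with elimination to a diene or simple return of the alcohol.
- **Fallback, from 16 (17 is bypassed):** the diazene is reached by C=N reduction instead of substitution. Condensation with TsNHNH2 (EtOH, cat. PPTS) should give the tosylhydrazone F7. Catecholborane (CHCl3, 0 °C) reduces it 1,2 to the allylic tosylhydrazine F8. NaOAc·3H2O in warm CHCl3 triggers loss of sulfinate and dinitrogen with the same alkene shift, rejoining the route at 21.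

Further compounds
F1 | step 9 | siloxycyclopropane, CH2 (C6) bridging C5 and C7 on the α face of 13 | CC(C)[C@]1(O[Si](CC)(CC)CC)CC[C@]2(C)C[C@]3(O[Si](CC)(CC)CC)C[C@@H]3[C@H](O[Si](CC)(CC)CC)[C@H]21
F2 | step 9 | 5-chloro-3β,4α-bis(triethylsilyloxy)-trans-hydroazulan-7-one (C5 epimers) | CC(C)[C@]1(O[Si](CC)(CC)CC)CC[C@]2(C)CC(=O)CC(Cl)[C@H](O[Si](CC)(CC)CC)[C@H]21
F3 | step 9 | 3β,4α-bis(triethylsilyloxy)-trans-hydroazul-5-en-7-one | CC(C)[C@]1(O[Si](CC)(CC)CC)CC[C@]2(C)CC(=O)C=C[C@H](O[Si](CC)(CC)CC)[C@H]21
F4 | step 9 | 5,6-dibromo-3β,4α-bis(triethylsilyloxy)-trans-hydroazulan-7-one (C5/C6 undefined) | CC(C)[C@]1(O[Si](CC)(CC)CC)CC[C@]2(C)CC(=O)C(Br)C(Br)[C@H](O[Si](CC)(CC)CC)[C@H]21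
F5 | step 7 | 3β-hydroxy-3α-isopropyl-8aβ-methyl-trans-hydrind-4-en-7-one | CC(C)[C@]1(O)CC[C@]2(C)CC(=O)C=C[C@H]21
F6 | step 7 | 4α-(pinacolatoboryl)-3β-hydroxy-3α-isopropyl-8aβ-methyl-trans-hydrindan-7-one | CC(C)[C@]1(O)CC[C@]2(C)CC(=O)C[C@H](B3OC(C)(C)C(C)(C)O3)[C@H]21
F7 | step 11 | tosylhydrazone of 16 | CC(C)[C@]1(O[Si](CC)(CC)CC)CC[C@]2(C)CC(=NNS(=O)(=O)c3ccc(C)cc3)C(Br)=C[C@H](O[Si](CC)(CC)CC)[C@H]21
F8 | step 11 | allylic tosylhydrazine from F7 (C7 undefined) | CC(C)[C@]1(O[Si](CC)(CC)CC)CC[C@]2(C)CC(NNS(=O)(=O)c3ccc(C)cc3)C(Br)=C[C@H](O[Si](CC)(CC)CC)[C@H]21
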